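**Plan**

1. Retrosynthesis: the two O-benzyl bonds are cut last. Ring B (the tetramethylcyclohexenedione) is then opened at two bonds: C4–C(=O) on one side (the ring-closing bond) and C(=O)–CMe2 on the other. This leads back to the aryl δ-lactone 11 (ring C fused to the benzene ring A) and keto ester 13; 11 is cut at the ring A acyl bond and at the ring A–benzylic carbon bond to phenol 5 and enal 2.
2. Enabling feature: C4 of ring B sits between two equivalent acyl carbons that each carry a CMe2, and the ring A oxygen ortho to the benzylic carbon is five atoms from one of them (O–C–C–CH–C4–C=O). That carbonyl can therefore be kept as the carbonyl of a chroman-2-one whose C3 is the future C4. The remaining chain O=C–CMe2–C(=O)–CHMe2 is methanol-opened dimethylketene dimer.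
3. Forward order: ring A is bought as an arene; ring C is fused to it (step 3); ring A is completed (steps 4 to 6); ring B is built in step 8 at the expense of ring C; step 9 frees the phenols.
4. Stereochemistry: the single stereocenter is set in step 3 by iminium catalysis (catalyst control). It stays locked in ring C, β to the lactone carbonyl, where it can neither ionise nor enolise, until ring B is formed.

Key step: step 8

Remark: ring B is a trione drawn as one enol tautomer; the two carbonyl carbons flanking C4 interchange by tautomerism, and 16, 17 and F5 are written in the tautomer of the target.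

**Step 1**
Reactants: 1 3-phenylpropanal
Product: 2 (E)-5-phenylpent-2-enal
Conditions: Ph3P=CHCHO (1.1 equiv), toluene, 80 °C
Reagents that add atoms: (triphenylphosphoranylidene)acetaldehyde O=CC=P(c1ccccc1)(c1ccccc1)c1ccccc1
Why: Wittig olefination with a formyl-stabilised ylide is E-selective and adds exactly two carbons to the aldehyde.

**Step 2**
Reactants: 3 2,6-dimethoxytoluene
Product: 5 3,5-dimethoxy-4-methylphenol, via aryl pinacol boronate 4 (not isolated)
Conditions: [Ir(OMe)(cod)]2 (1.5 mol%), 4,4'-di-tert-butyl-2,2'-bipyridine (3 mol%), B2pin2 (1.0 equiv), THF, 80 °C; then Oxone, acetone/H2O, rt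
Reagents that add atoms: bis(pinacolato)diboron CC1(C)OB(OC1(C)C)B1OC(C)(C)C(C)(C)O1 (boron carried in intermediate 4 only); Oxone, potassium peroxymonosulfate [K+].[O-]S(=O)(=O)OO (the phenol oxygen)
Why: Sterically governed iridium-catalysed C–H borylation of a 1,2,3-trisubstituted arene should occur at the only C–H without an ortho substituent, and the boronate is oxidised to the phenol in the same flask (one-pot C–H borylation/oxidation).

**Step 3**
Reactants: 5 3,5-dimethoxy-4-methylphenol; 2 (E)-5-phenylpent-2-enal
Product: 7 (4S)-5,7-dimethoxy-6-methyl-4-(2-phenylethyl)chroman-2-one, via lactol 6 (not isolated)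
Conditions: (R)-2-[diphenyl(trimethylsilyloxy)methyl]pyrrolidine (20 mol%), PhCO2H (20 mol%), toluene, 0 °C; silica plug; then (n-Pr4N)RuO4 (5 mol%), N-methylmorpholine N-oxide, 4 Å MS, CH2Cl2, rt
Reagents that add atoms: none
Why: Iminium-ion Friedel–Crafts alkylation of an electron-rich hydroxyarene by an enal with hemiacetalisation, then Ley–Griffith oxidation of the lactol, should give the lactone; the diphenyl(silyloxy)methyl group of the (R)-catalyst shields one face of the E-iminium so that the arene carbon ortho to OH adds to the Si face of C3 of the enal and sets the (4S) center, and the two ortho positions of 5 are equivalent by symmetry.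

**Step 4**
Reactants: 7 (4S)-5,7-dimethoxy-6-methyl-4-(2-phenylethyl)chroman-2-one
Product: 8 (4S)-5,7-dihydroxy-6-methyl-4-(2-phenylethyl)chroman-2-one
Conditions: BBr3 (3 equiv), CH2Cl2, −78 °C → rt; H2O
Reagents that add atoms: none
Why: Boron tribromide ether cleavage (bromide attack on the O-methyl of the aryloxyborane complex) should remove both methyl groups while the lactone and the non-enolisable benzylic center stay intact.

**Step 5**
Reactants: 8 (4S)-5,7-dihydroxy-6-methyl-4-(2-phenylethyl)chroman-2-one; 9 3-phenylpropanoic acid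
Product: 10 (4S)-5,7-dihydroxy-6-methyl-4-(2-phenylethyl)-8-(3-phenylpropanoyl)chroman-2-one
Conditions: BF3·OEt2 (neat), 80 °C; aq. NaOAc
Reagents that add atoms: none
Why: Boron trifluoride-mediated Friedel–Crafts acylation of a resorcinol-type ring with a free carboxylic acid (the standard dihydrochalcone synthesis) can only occur at C8, the single unsubstituted ring carbon, ortho to the 7-OH and para to the 5-OH.

**Step 6**
Reactants: 10 (4S)-5,7-dihydroxy-6-methyl-4-(2-phenylethyl)-8-(3-phenylpropanoyl)chroman-2-one
Product: 11 (4S)-5,7-bis(benzyloxy)-6-methyl-4-(2-phenylethyl)-8-(3-phenylpropanoyl)chroman-2-one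
Conditions: BnBr (2.5 equiv), K2CO3, n-Bu4NI (cat.), DMF, 50 °C
Reagents that add atoms: benzyl bromide BrCc1ccccc1
Why: Williamson etherification of both phenols removes the acidic hydroxyls before the enolate chemistry of step 8, and carbonate in dry DMF is too weak to enolise or open the lactone.

**Step 7**
Reactants: 12 2,2,4,4-tetramethylcyclobutane-1,3-dione
Product: 13 methyl 2,2,4-trimethyl-3-oxopentanoate
Conditions: NaOMe (5 mol%), MeOH, reflux; distillation
Reagents that add atoms: methanol CO
Why: Methoxide adds to a carbonyl of the strained dione and the cyclobutanolate opens by retro-Claisen cleavage, the known alcoholysis of dimethylketene dimer.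

**Step 8**
Reactants: 11 (4S)-5,7-bis(benzyloxy)-6-methyl-4-(2-phenylethyl)-8-(3-phenylpropanoyl)chroman-2-one; 13 methyl 2,2,4-trimethyl-3-oxopentanoate
Product: 16 4-[(1R)-1-[2,4-bis(benzyloxy)-6-hydroxy-3-methyl-5-(3-phenylpropanoyl)phenyl]-3-phenylpropyl]-5-hydroxy-2,2,6,6-tetramethylcyclohex-4-ene-1,3-dione, via lithium enolate 14 (not isolated), via ring-opened lithium aryloxide 15 (not isolated)
Conditions: 13 (3 equiv), LiN(i-Pr)2 (3 equiv), THF, −78 °C; 11, −78 °C → rt; cold 1 M HCl to pH 3
Reagents that add atoms: none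
Why: Proposed new method: the tetrasubstituted lithium enolate 14 should attack the aryl-ester carbonyl of ring C (C2 of the chromanone) through carbon and the tetrahedral intermediate should expel the ring A aryloxide to give 15, whose only enolisable position besides the shielded aryl ketone is the CH2 that was C3 of the lactone; excess 14 enolises it and this enolate closes ring B on the methyl ester with loss of methoxide, the sequence being drained by irreversible deprotonation of the 2-substituted trione. The closest known reaction types are the crossed Claisen acylation of preformed ketone enolates by aryl esters and lactones, the C-acylation of preformed enolates of α,α-disubstituted β-keto esters by acyl chlorides, and the Dieckmann closure of 3,5-dioxo esters to cyclohexane-1,3,5-triones of the syncarpic acid type. Ring B closes in the 6-(enolendo)-exo-trig mode, the enolate carbon attacking the ester carbonyl carbon. No stereocenter is created: the (4S) center of 11 is β to the lactone carbonyl, never becomes part of an enolate, and appears in 16 with the descriptor R only because the substituent priorities change. The step needs C- over O-acylation of 14 and attack at the lactone in preference to the aryl ketone; the lithium counter-ion in THF favours carbon, O-acylation is reversible because the neighbouring aryloxide can return the enol ester to the lactone, and the ketone on ring A is twisted and flanked by two ortho substituents. Excess base holds the product as its dianion, in which heterolysis of the benzylic C–C bond to an ortho-quinone methide (the path by which such adducts lose configuration) is disfavoured.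

**Step 9**
Reactants: 16 4-[(1R)-1-[2,4-bis(benzyloxy)-6-hydroxy-3-methyl-5-(3-phenylpropanoyl)phenyl]-3-phenylpropyl]-5-hydroxy-2,2,6,6-tetramethylcyclohex-4-ene-1,3-dione
Product: 17 5-hydroxy-2,2,6,6-tetramethyl-4-[(1R)-3-phenyl-1-[2,4,6-trihydroxy-3-methyl-5-(3-phenylpropanoyl)phenyl]propyl]cyclohex-4-ene-1,3-dione (CNP0236721.1)
Conditions: H2 (1 atm), Pd/C (10 wt%), EtOAc, rt
Reagents that add atoms: none
Why: Hydrogenolysis of the two benzyl aryl ethers over Pd/C is neutral, so the benzylic stereocenter, the chelated aryl ketone and the enolised trione are expected to survive.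

**Compound list**

1 | 3-phenylpropanal | O=CCCc1ccccc1 | starting material
2 | (E)-5-phenylpent-2-enal | O=C/C=C/CCc1ccccc1 | intermediate
3 | 2,6-dimethoxytoluene (1,3-dimethoxy-2-methylbenzene) | COc1cccc(OC)c1C | starting material
4 | 2-(3,5-dimethoxy-4-methylphenyl)-4,4,5,5-tetramethyl-1,3,2-dioxaborolane | COc1cc(cc(OC)c1C)B1OC(C)(C)C(C)(C)O1 | intermediate
5 | 3,5-dimethoxy-4-methylphenol | COc1cc(O)cc(OC)c1C | intermediate
6 | (4S)-5,7-dimethoxy-6-methyl-4-(2-phenylethyl)chroman-2-ol, mixture of anomers at C2 | OC1C[C@H](CCc2ccccc2)c2c(OC)c(C)c(OC)cc2O1 | intermediate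
7 | (4S)-5,7-dimethoxy-6-methyl-4-(2-phenylethyl)chroman-2-one | O=C1C[C@H](CCc2ccccc2)c2c(OC)c(C)c(OC)cc2O1 | intermediate
8 | (4S)-5,7-dihydroxy-6-methyl-4-(2-phenylethyl)chroman-2-one | O=C1C[C@H](CCc2ccccc2)c2c(O)c(C)c(O)cc2O1 | intermediate
9 | 3-phenylpropanoic acid | OC(=O)CCc1ccccc1 | starting material
10 | (4S)-5,7-dihydroxy-6-methyl-4-(2-phenylethyl)-8-(3-phenylpropanoyl)chroman-2-one | O=C1C[C@H](CCc2ccccc2)c2c(O)c(C)c(O)c(C(=O)CCc3ccccc3)c2O1 | intermediate
11 | (4S)-5,7-bis(benzyloxy)-6-methyl-4-(2-phenylethyl)-8-(3-phenylpropanoyl)chroman-2-one | O=C1C[C@H](CCc2ccccc2)c2c(OCc3ccccc3)c(C)c(OCc3ccccc3)c(C(=O)CCc3ccccc3)c2O1 | intermediate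
12 | 2,2,4,4-tetramethylcyclobutane-1,3-dione (dimethylketene dimer) | CC1(C)C(=O)C(C)(C)C1=O | starting material
13 | methyl 2,2,4-trimethyl-3-oxopentanoate | COC(=O)C(C)(C)C(=O)C(C)C | intermediate
14 | lithium 1-methoxy-2,2,4-trimethyl-1-oxopent-3-en-3-olate (lithium enolate of 13) | [Li+].[O-]C(=C(C)C)C(C)(C)C(=O)OC | intermediate
15 | lithium aryloxide of methyl (7S)-7-[2,4-bis(benzyloxy)-6-hydroxy-3-methyl-5-(3-phenylpropanoyl)phenyl]-2,2,4,4-tetramethyl-3,5-dioxo-9-phenylnonanoate | [Li+].[O-]c1c(C(=O)CCc2ccccc2)c(OCc2ccccc2)c(C)c(OCc2ccccc2)c1[C@@H](CCc1ccccc1)CC(=O)C(C)(C)C(=O)C(C)(C)C(=O)OC | intermediate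
16 | 4-[(1R)-1-[2,4-bis(benzyloxy)-6-hydroxy-3-methyl-5-(3-phenylpropanoyl)phenyl]-3-phenylpropyl]-5-hydroxy-2,2,6,6-tetramethylcyclohex-4-ene-1,3-dione | Cc1c(OCc2ccccc2)c(C(=O)CCc2ccccc2)c(O)c([C@@H](CCc2ccccc2)C2=C(O)C(C)(C)C(=O)C(C)(C)C2=O)c1OCc1ccccc1 | intermediate
17 | 5-hydroxy-2,2,6,6-tetramethyl-4-[(1R)-3-phenyl-1-[2,4,6-trihydroxy-3-methyl-5-(3-phenylpropanoyl)phenyl]propyl]cyclohex-4-ene-1,3-dione (CNP0236721.1) | Cc1c(O)c(C(=O)CCc2ccccc2)c(O)c([C@@H](CCc2ccccc2)C2=C(O)C(C)(C)C(=O)C(C)(C)C2=O)c1O | target

**Count and risks**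

Total step count: 9. Longest linear sequence: 7 steps (steps 2, 3, 4, 5, 6, 8, 9; from 3 to 17).

Steps most likely to fail, in order: step 8, step 3, step 5.

Step 8. The hindered enolate may be acylated on oxygen or may only transfer a proton to the lactone, whose enolate can then self-condense; the relay may also stall before ring closure. The fallback uses known chemistry and sets out from 11. Methanolysis of the lactone (NaOMe, MeOH) and benzylation of the liberated phenoxide in the same flask (BnBr, K2CO3, DMF) should give methyl (3S)-3-[2,4,6-tris(benzyloxy)-3-methyl-5-(3-phenylpropanoyl)phenyl]-5-phenylpentanoate F1. Saponification (LiOH, THF/H2O) gives the corresponding pentanoic acid F2, and (COCl)2 with catalytic DMF gives the pentanoyl chloride F3. Addition of F3 to enolate 14 (from 13 and LiN(i-Pr)2, THF, −78 °C) should give methyl (7S)-7-[2,4,6-tris(benzyloxy)-3-methyl-5-(3-phenylpropanoyl)phenyl]-2,2,4,4-tetramethyl-3,5-dioxo-9-phenylnonanoate F4 by C-acylation with an acyl chloride. Dieckmann closure (KOt-Bu, THF) then gives the tris(benzyl ether) of the target F5, and hydrogenolysis (H2, Pd/C, EtOAc) brings the sequence back to the route at 17.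

Step 3. Facial selectivity of the iminium addition may be insufficient with an aliphatic enal, or the phenol oxygen may add in an oxa-Michael sense. The fallback sets out from 5 and moves the stereo-determining event from C–C formation to hydride delivery. Pechmann condensation of 5 with commercial ethyl 3-oxo-5-phenylpentanoate (MeSO3H, rt) should give 5,7-dimethoxy-6-methyl-4-(2-phenylethyl)-2H-chromen-2-one F6 as a single isomer because 5 is symmetric. Copper hydride conjugate reduction (Cu(OAc)2·H2O, DTBM-SEGPHOS, (EtO)2MeSiH, t-BuOH, toluene) then returns to the route at 7. The ligand enantiomer is the one that delivers hydride to the face of C4 giving the (4S) lactone; any over-reduced lactol is returned to 7 by the oxidation of step 3.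

Step 5. Acylation may stop at the phenol ester, or the lactone may scramble in hot BF3·OEt2. The fallback sets out from 8 and replaces the acylium electrophile by a nitrile (Hoesch reaction). 3-Phenylpropanenitrile, ZnCl2 and HCl gas in Et2O at 0 °C should give the C8 ketiminium chloride F7, which is hydrolysed in warm water and returns to the route at 10.

**Further compounds**

F1 | step 8 | methyl (3S)-3-[2,4,6-tris(benzyloxy)-3-methyl-5-(3-phenylpropanoyl)phenyl]-5-phenylpentanoate | COC(=O)C[C@H](CCc1ccccc1)c1c(OCc2ccccc2)c(C)c(OCc2ccccc2)c(C(=O)CCc2ccccc2)c1OCc1ccccc1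
F2 | step 8 | (3S)-3-[2,4,6-tris(benzyloxy)-3-methyl-5-(3-phenylpropanoyl)phenyl]-5-phenylpentanoic acid | OC(=O)C[C@H](CCc1ccccc1)c1c(OCc2ccccc2)c(C)c(OCc2ccccc2)c(C(=O)CCc2ccccc2)c1OCc1ccccc1
F3 | step 8 | (3S)-3-[2,4,6-tris(benzyloxy)-3-methyl-5-(3-phenylpropanoyl)phenyl]-5-phenylpentanoyl chloride | ClC(=O)C[C@H](CCc1ccccc1)c1c(OCc2ccccc2)c(C)c(OCc2ccccc2)c(C(=O)CCc2ccccc2)c1OCc1ccccc1
F4 | step 8 | methyl (7S)-7-[2,4,6-tris(benzyloxy)-3-methyl-5-(3-phenylpropanoyl)phenyl]-2,2,4,4-tetramethyl-3,5-dioxo-9-phenylnonanoate | COC(=O)C(C)(C)C(=O)C(C)(C)C(=O)C[C@H](CCc1ccccc1)c1c(OCc2ccccc2)c(C)c(OCc2ccccc2)c(C(=O)CCc2ccccc2)c1OCc1ccccc1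
F5 | step 8 | 4-[(1R)-1-[2,4,6-tris(benzyloxy)-3-methyl-5-(3-phenylpropanoyl)phenyl]-3-phenylpropyl]-5-hydroxy-2,2,6,6-tetramethylcyclohex-4-ene-1,3-dione | Cc1c(OCc2ccccc2)c(C(=O)CCc2ccccc2)c(OCc2ccccc2)c([C@@H](CCc2ccccc2)C2=C(O)C(C)(C)C(=O)C(C)(C)C2=O)c1OCc1ccccc1
F6 | step 3 | 5,7-dimethoxy-6-methyl-4-(2-phenylethyl)-2H-chromen-2-one | O=C1C=C(CCc2ccccc2)c2c(OC)c(C)c(OC)cc2O1
F7 | step 5 | (4S)-5,7-dihydroxy-6-methyl-4-(2-phenylethyl)-8-(3-phenylpropanimidoyl)chroman-2-one hydrochloride (ketiminium chloride) | O=C1C[C@H](CCc2ccccc2)c2c(O)c(C)c(O)c(C(=[NH2+])CCc3ccccc3)c2O1.[Cl-]
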